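**Plan** (labdane numbering: ring A = C1–C5 + C10, ring B = C5–C10, side chain C11–C16 on C9, C17 on C8, C18/C19 on C4, C20 on C10)

1. Retrosynthesis: both acetates go on last; the C17 methyl is cut from C8 (C7=C8 enol triflate of a C8 ketone), which turns ring B into a cyclohexanone, i.e. the hydrolysed adduct of a 2-alkoxydiene.
2. C6–C7 and C5–C10 are then cut together. C5–C10 is the bond shared by rings A and B, and the chain C1–C4 joins C10 to C5, so one intramolecular [4+2] of the acyclic triene C7=C8(OMe)–C9=C10 / C5=C6–SO2Ph makes both rings. The sulfone on C6 activates the dienophile and later leaves, which fixes where the enolate forms.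
3. The triene is cut at C10–C20 (Negishi coupling on a Z-enol triflate), C9–C11 (β-keto ester alkylation), C1–C2 (aldol) and C7=C8 (ester methylenation).
4. Forward: aldehyde + dienolate → δ-hydroxy β-keto ester → alkylation with the side-chain iodide → stereodefined tetrasubstituted enoate → methoxydiene → both rings at once → C8 ketone/enone → enol triflate → C17 methyl → diacetate.
5. Stereochemistry: C13 from methyl hydrogen (R)-3-methylglutarate; C2 from a catalytic asymmetric aldol; C5 and C10 from C2 through the chair-like endo transition state; C9 by protonation anti to the C10 methyl.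

Key step: step 13

Remarks: compounds 1, 2, 5 and 9 are taken as commercial. Assumption: the titanium (S)-BINOLate in step 3 directs the dienolate to the si face of aldehyde 4, as such catalysts do with aldehydes in related aldol and allylation reactions; if the sense is opposite, (R)-BINOL is used.

**Route**

Step 1
Reactants: 1 2,2-dimethylpent-4-enal; 2 diethyl [(phenylsulfonyl)methyl]phosphonate
Product: 3 {[(1E)-3,3-dimethylhexa-1,5-dien-1-yl]sulfonyl}benzene
Conditions: NaH, THF, 0 °C → rt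
Reagents that add atoms: none
Why: Horner–Wadsworth–Emmons olefination of a non-enolisable α-quaternary aldehyde with a sulfonyl-stabilised phosphonate anion should give the E-vinyl sulfone, i.e. C5=C6 with the removable activating group on C6.

Step 2
Reactants: 3 {[(1E)-3,3-dimethylhexa-1,5-dien-1-yl]sulfonyl}benzene
Product: 4 (4E)-3,3-dimethyl-5-(phenylsulfonyl)pent-4-enal
Conditions: O3, CH2Cl2, −78 °C, Sudan Red 7B end-point; then Me2S, −78 °C → rt
Reagents that add atoms: ozone, O=[O+][O-]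
Why: Ozonolysis with reductive work-up; electrophilic ozone should consume the terminal alkene well before the electron-poor vinyl sulfone, the dye marking the end-point.

Step 3
Reactants: 4 (4E)-3,3-dimethyl-5-(phenylsulfonyl)pent-4-enal; 5 1-methoxy-1,3-bis(trimethylsilyloxy)buta-1,3-diene
Product: 7 methyl (5R,8E)-5-hydroxy-7,7-dimethyl-3-oxo-9-(phenylsulfonyl)non-8-enoate, via bis-silylated aldol adduct 6 (not isolated)
Conditions: Ti(OiPr)4 (10 mol %), (S)-BINOL (10 mol %), 4 Å MS, THF, −78 °C → rt; then CF3CO2H, THF–H2O, 0 °C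
Reagents that add atoms: none
Why: Catalytic asymmetric vinylogous Mukaiyama aldol addition, in which the chiral titanium BINOLate activates the aldehyde and the terminal carbon of the bis-silyl dienolate should attack its si face to set C2 (5R in 7), acid then removing the silyl groups.

Step 4
Reactants: 7 methyl (5R,8E)-5-hydroxy-7,7-dimethyl-3-oxo-9-(phenylsulfonyl)non-8-enoate
Product: 8 methyl (5R,8E)-5-(tert-butyldimethylsilyloxy)-7,7-dimethyl-3-oxo-9-(phenylsulfonyl)non-8-enoate
Conditions: TBSCl, imidazole, DMF, 0 °C → rt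
Reagents that add atoms: tert-butyldimethylsilyl chloride (TBSCl), CC(C)(C)[Si](C)(C)Cl
Why: Silyl ether formation blocks lactonisation and dehydration of the δ-hydroxy β-keto ester and supplies the group that later sits equatorial in the cycloaddition.

Step 5
Reactants: 9 (3R)-5-methoxy-3-methyl-5-oxopentanoic acid [methyl hydrogen (R)-3-methylglutarate]
Product: 10 methyl (3R)-5-hydroxy-3-methylpentanoate
Conditions: BH3·SMe2, THF, −10 °C → rt; aq. work-up
Reagents that add atoms: none
Why: Chemoselective borane reduction of the carboxylic acid (via the acyloxyborane) in the presence of the ester differentiates the two ends without touching the C13 stereocentre.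

Step 6
Reactants: 10 methyl (3R)-5-hydroxy-3-methylpentanoate
Product: 11 methyl (3R)-5-(tert-butyldimethylsilyloxy)-3-methylpentanoate
Conditions: TBSCl, imidazole, CH2Cl2, 0 °C → rt
Reagents that add atoms: tert-butyldimethylsilyl chloride (TBSCl), CC(C)(C)[Si](C)(C)Cl
Why: Prompt silylation of the primary alcohol (the future C15–O) prevents lactonisation and matches the protecting group on C2 for a single late deprotection.

Step 7
Reactants: 11 methyl (3R)-5-(tert-butyldimethylsilyloxy)-3-methylpentanoate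
Product: 12 (3S)-5-(tert-butyldimethylsilyloxy)-3-methylpentan-1-ol
Conditions: LiAlH4, Et2O, 0 °C
Reagents that add atoms: none
Why: Hydride reduction of the ester to the primary alcohol (future C11) leaves the silyl ether and the stereocentre intact; the descriptor changes only through priority.

Step 8
Reactants: 12 (3S)-5-(tert-butyldimethylsilyloxy)-3-methylpentan-1-ol
Product: 13 tert-butyl{[(3R)-5-iodo-3-methylpentyl]oxy}dimethylsilane
Conditions: I2, PPh3, imidazole, CH2Cl2, 0 °C → rt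
Reagents that add atoms: iodine, II
Why: Appel-type iodination by SN2 displacement of the primary oxyphosphonium ion gives the unhindered primary iodide.

Step 9
Reactants: 8 methyl (5R,8E)-5-(tert-butyldimethylsilyloxy)-7,7-dimethyl-3-oxo-9-(phenylsulfonyl)non-8-enoate; 13 tert-butyl{[(3R)-5-iodo-3-methylpentyl]oxy}dimethylsilane
Product: 14 methyl (5R,8E)-5-(tert-butyldimethylsilyloxy)-2-[(3S)-5-(tert-butyldimethylsilyloxy)-3-methylpentyl]-7,7-dimethyl-3-oxo-9-(phenylsulfonyl)non-8-enoate (both C2 epimers)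
Conditions: NaH, THF–DMF (4:1), 0 °C; then 13, 50 °C
Reagents that add atoms: none
Why: Acetoacetic ester C-alkylation of the doubly stabilised enolate with a primary iodide forms C9–C11; the new centre is lost in step 10, and the hindered vinyl sulfone should not compete as a Michael acceptor.

Step 10
Reactants: 14 methyl (5R,8E)-5-(tert-butyldimethylsilyloxy)-2-[(3S)-5-(tert-butyldimethylsilyloxy)-3-methylpentyl]-7,7-dimethyl-3-oxo-9-(phenylsulfonyl)non-8-enoate
Product: 15 methyl (2Z,5R,8E)-5-(tert-butyldimethylsilyloxy)-2-[(3S)-5-(tert-butyldimethylsilyloxy)-3-methylpentyl]-7,7-dimethyl-9-(phenylsulfonyl)-3-(trifluoromethylsulfonyloxy)nona-2,8-dienoate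
Conditions: NaH, Et2O, 0 °C; then Tf2O, −78 → 0 °C
Reagents that add atoms: trifluoromethanesulfonic anhydride (Tf2O), O=S(=O)(OS(=O)(=O)C(F)(F)F)C(F)(F)F
Why: O-Sulfonylation of the sodium-chelated enolate of the α-alkyl β-keto ester should give the Z-enol triflate (OTf cis to CO2Me), which fixes the geometry of the future C9=C10 bond.

Step 11
Reactants: 15 methyl (2Z,5R,8E)-5-(tert-butyldimethylsilyloxy)-2-[(3S)-5-(tert-butyldimethylsilyloxy)-3-methylpentyl]-7,7-dimethyl-9-(phenylsulfonyl)-3-(trifluoromethylsulfonyloxy)nona-2,8-dienoate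
Product: 16 methyl (2E,5R,8E)-5-(tert-butyldimethylsilyloxy)-2-[(3S)-5-(tert-butyldimethylsilyloxy)-3-methylpentyl]-3,7,7-trimethyl-9-(phenylsulfonyl)nona-2,8-dienoate
Conditions: MeZnCl, Pd(PPh3)4 (5 mol %), THF, 50 °C
Reagents that add atoms: methylzinc chloride, C[Zn]Cl
Why: Negishi cross-coupling of the activated β-(triflyloxy)acrylate proceeds with retention, placing the C20 methyl cis to the ester and the C1 chain trans to it; the organozinc should leave ester and vinyl sulfone alone.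

Step 12
Reactants: 16 methyl (2E,5R,8E)-5-(tert-butyldimethylsilyloxy)-2-[(3S)-5-(tert-butyldimethylsilyloxy)-3-methylpentyl]-3,7,7-trimethyl-9-(phenylsulfonyl)nona-2,8-dienoate
Product: 17 {[(1E,5R,7E)-5-(tert-butyldimethylsilyloxy)-8-[(3S)-5-(tert-butyldimethylsilyloxy)-3-methylpentyl]-9-methoxy-3,3,7-trimethyldeca-1,7,9-trien-1-yl]sulfonyl}benzene
Conditions: Cp2Ti(μ-CH2)(μ-Cl)AlMe2, pyridine, THF–PhMe, −40 → 0 °C; aq. NaOH quench, basic Al2O3 filtration
Reagents that add atoms: Cp2Ti(μ-CH2)(μ-Cl)AlMe2, C[Al-]1(C)C[Ti]([Cl+]1)(C2C=CC=C2)C3C=CC=C3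
Why: Tebbe methylenation of the conjugated ester carbonyl gives the methyl enol ether, i.e. the 2-methoxydiene C7=C8(OMe)–C9=C10 with C7 delivered by the titanium methylidene; silyl ethers and the sulfone should be inert to the oxophilic carbene.

Step 13
Reactants: 17 {[(1E,5R,7E)-5-(tert-butyldimethylsilyloxy)-8-[(3S)-5-(tert-butyldimethylsilyloxy)-3-methylpentyl]-9-methoxy-3,3,7-trimethyldeca-1,7,9-trien-1-yl]sulfonyl}benzene
Product: 18 trans-fused cycloadduct, 2,15-bis(tert-butyldimethylsilyloxy)-8-methoxy-6-(phenylsulfonyl)-17-norlabd-8-ene (H-5 trans to the C10 methyl; sulfonyl on C6 cis to H-5; silyloxy on C2 trans to the C10 methyl; C2 R, C13 S)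
Conditions: PhMe (0.01 M), BHT (cat.), Et3N (1 vol %), sealed tube, 135 °C
Reagents that add atoms: none
Why: Thermal, concerted but asynchronous intramolecular [4+2] cycloaddition of a 1,7,9-decatriene, in which the 2-methoxydiene C7=C8(OMe)–C9=C10 adds to the E-vinyl sulfone C5=C6; the closest known reaction type is the type 1 intramolecular Diels–Alder reaction of terminally sulfonyl- or ester-activated decatrienes to trans-fused octalins. Ring B (C5–C10) is closed as the cycloaddition ring through the new C6–C7 and C5–C10 bonds, and ring A (C1–C5, C10) is closed by the same C5–C10 bond because the four-carbon tether C1–C4 links the diene terminus C10 to the dienophile carbon C5 (both closures six-membered, regiochemistry enforced by the tether). C10 and C5 should come out trans from the tether-exo, sulfonyl-endo chair-like transition state (Alder endo preference of the E-sulfonyl group; in the tether-endo alternative the C4 gem-dimethyl group is pushed under the diene against the C9 substituent), and the E geometry of the dienophile places the C6 sulfonyl cis to H-5. The absolute sense is relayed from C2: its silyloxy group must sit equatorial in the forming ring A chair, because an axial one would be 1,3-diaxial to both the C10 methyl and the axial C4 methyl, so only one diene face is attacked. The step needs the E geometry of C9=C10 (tether trans to C8, secured in steps 10 and 11), a rate high enough to outrun a 1,5-hydrogen shift of the Z-methyl diene (helped by sulfone activation, the donor methoxy group and the Thorpe–Ingold effect of the C4 gem-dimethyl group), and acid-free conditions for the enol ether (Et3N, BHT).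

Step 14
Reactants: 18 trans-fused cycloadduct, 2,15-bis(tert-butyldimethylsilyloxy)-8-methoxy-6-(phenylsulfonyl)-17-norlabd-8-ene
Product: 20 2,15-bis(tert-butyldimethylsilyloxy)-17-norlabd-6-en-8-one (trans-fused; H-9 cis to H-5, side chain equatorial), via β-sulfonyl ketone 19 (not isolated)
Conditions: (CO2H)2, THF–H2O, 0 °C → rt; then DBU, CH2Cl2, 0 °C → rt
Reagents that add atoms: water, O
Why: Mild acid hydrolysis of the enol ether protonates C9 on the face anti to the axial C10 methyl (side chain equatorial) and unveils the C8 ketone, after which E1cB loss of benzenesulfinate from the β-sulfonyl ketone gives the C6=C7 enone and removes the activating group.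

Step 15
Reactants: 20 2,15-bis(tert-butyldimethylsilyloxy)-17-norlabd-6-en-8-one
Product: 22 2,15-bis(tert-butyldimethylsilyloxy)-8-(trifluoromethylsulfonyloxy)-17-norlabd-7-ene (C7=C8 enol triflate), via lithium enolate 21 (not isolated)
Conditions: LiBH(s-Bu)3, THF, −78 °C; then PhNTf2, −78 → 0 °C
Reagents that add atoms: N-phenylbis(trifluoromethanesulfonimide) (PhNTf2), O=S(=O)(N(c1ccccc1)S(=O)(=O)C(F)(F)F)C(F)(F)F
Why: Conjugate hydride reduction of the β-unsubstituted cyclohexenone (1,2-attack is hindered by the C9 substituent) gives the C7=C8 enolate regiospecifically, and O-triflation traps it without equilibration, so C9 is untouched.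

Step 16
Reactants: 22 2,15-bis(tert-butyldimethylsilyloxy)-8-(trifluoromethylsulfonyloxy)-17-norlabd-7-ene
Product: 23 tert-butyl{[(2R,4aR,8R,8aR)-8-[(3S)-5-(tert-butyldimethylsilyloxy)-3-methylpentyl]-4,4,7,8a-tetramethyl-1,2,3,4,4a,5,8,8a-octahydronaphthalen-2-yl]oxy}dimethylsilane
Conditions: MeZnCl, Pd(PPh3)4 (5 mol %), THF, 60 °C
Reagents that add atoms: methylzinc chloride, C[Zn]Cl
Why: Negishi methylation of the cyclohexenyl triflate installs C17 on C8 and leaves the trisubstituted C7=C8 alkene where the triflate fixed it.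

Step 17
Reactants: 23 tert-butyl{[(2R,4aR,8R,8aR)-8-[(3S)-5-(tert-butyldimethylsilyloxy)-3-methylpentyl]-4,4,7,8a-tetramethyl-1,2,3,4,4a,5,8,8a-octahydronaphthalen-2-yl]oxy}dimethylsilane
Product: 25 (2R,4aR,8R,8aR)-8-[(3S)-5-acetoxy-3-methylpentyl]-4,4,7,8a-tetramethyl-1,2,3,4,4a,5,8,8a-octahydronaphthalen-2-yl acetate, via diol 24 (not isolated)
Conditions: Bu4NF, THF, rt → 40 °C; then Et3N, DMAP (cat.), Ac2O, 0 °C → rt
Reagents that add atoms: acetic anhydride, CC(=O)OC(C)=O
Why: Fluoride cleaves both silyl ethers and the resulting alkoxides are acetylated in the same flask (nucleophilic acyl substitution with DMAP catalysis), under conditions that do not move the C7=C8 alkene.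

**Compound list**

1 | 2,2-dimethylpent-4-enal | C=CCC(C)(C)C=O | starting material
2 | diethyl [(phenylsulfonyl)methyl]phosphonate | CCOP(=O)(CS(=O)(=O)c1ccccc1)OCC | starting material
3 | {[(1E)-3,3-dimethylhexa-1,5-dien-1-yl]sulfonyl}benzene | C=CCC(C)(C)/C=C/S(=O)(=O)c1ccccc1 | intermediate
4 | (4E)-3,3-dimethyl-5-(phenylsulfonyl)pent-4-enal | O=CCC(C)(C)/C=C/S(=O)(=O)c1ccccc1 | intermediate
5 | 1-methoxy-1,3-bis(trimethylsilyloxy)buta-1,3-diene (C1=C2 geometry immaterial) | COC(O[Si](C)(C)C)=CC(=C)O[Si](C)(C)C | starting material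
6 | (5R,8E)-1-methoxy-7,7-dimethyl-9-(phenylsulfonyl)-1,5-bis(trimethylsilyloxy)nona-1,8-dien-3-one (bis-silylated aldol adduct, not isolated; ketene acetal geometry immaterial) | COC(O[Si](C)(C)C)=CC(=O)C[C@H](O[Si](C)(C)C)CC(C)(C)/C=C/S(=O)(=O)c1ccccc1 | intermediate
7 | methyl (5R,8E)-5-hydroxy-7,7-dimethyl-3-oxo-9-(phenylsulfonyl)non-8-enoate | COC(=O)CC(=O)C[C@H](O)CC(C)(C)/C=C/S(=O)(=O)c1ccccc1 | intermediate
8 | methyl (5R,8E)-5-(tert-butyldimethylsilyloxy)-7,7-dimethyl-3-oxo-9-(phenylsulfonyl)non-8-enoate | COC(=O)CC(=O)C[C@H](O[Si](C)(C)C(C)(C)C)CC(C)(C)/C=C/S(=O)(=O)c1ccccc1 | intermediate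
9 | (3R)-5-methoxy-3-methyl-5-oxopentanoic acid [methyl hydrogen (R)-3-methylglutarate] | COC(=O)C[C@H](C)CC(O)=O | starting material
10 | methyl (3R)-5-hydroxy-3-methylpentanoate | COC(=O)C[C@H](C)CCO | intermediate
11 | methyl (3R)-5-(tert-butyldimethylsilyloxy)-3-methylpentanoate | COC(=O)C[C@H](C)CCO[Si](C)(C)C(C)(C)C | intermediate
12 | (3S)-5-(tert-butyldimethylsilyloxy)-3-methylpentan-1-ol | OCC[C@H](C)CCO[Si](C)(C)C(C)(C)C | intermediate
13 | tert-butyl{[(3R)-5-iodo-3-methylpentyl]oxy}dimethylsilane | ICC[C@H](C)CCO[Si](C)(C)C(C)(C)C | intermediate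
14 | methyl (5R,8E)-5-(tert-butyldimethylsilyloxy)-2-[(3S)-5-(tert-butyldimethylsilyloxy)-3-methylpentyl]-7,7-dimethyl-3-oxo-9-(phenylsulfonyl)non-8-enoate (both C2 epimers) | COC(=O)C(CC[C@H](C)CCO[Si](C)(C)C(C)(C)C)C(=O)C[C@H](O[Si](C)(C)C(C)(C)C)CC(C)(C)/C=C/S(=O)(=O)c1ccccc1 | intermediate
15 | methyl (2Z,5R,8E)-5-(tert-butyldimethylsilyloxy)-2-[(3S)-5-(tert-butyldimethylsilyloxy)-3-methylpentyl]-7,7-dimethyl-9-(phenylsulfonyl)-3-(trifluoromethylsulfonyloxy)nona-2,8-dienoate | COC(=O)/C(CC[C@H](C)CCO[Si](C)(C)C(C)(C)C)=C(\OS(=O)(=O)C(F)(F)F)C[C@H](O[Si](C)(C)C(C)(C)C)CC(C)(C)/C=C/S(=O)(=O)c1ccccc1 | intermediate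
16 | methyl (2E,5R,8E)-5-(tert-butyldimethylsilyloxy)-2-[(3S)-5-(tert-butyldimethylsilyloxy)-3-methylpentyl]-3,7,7-trimethyl-9-(phenylsulfonyl)nona-2,8-dienoate | COC(=O)/C(CC[C@H](C)CCO[Si](C)(C)C(C)(C)C)=C(\C)C[C@H](O[Si](C)(C)C(C)(C)C)CC(C)(C)/C=C/S(=O)(=O)c1ccccc1 | intermediate
17 | {[(1E,5R,7E)-5-(tert-butyldimethylsilyloxy)-8-[(3S)-5-(tert-butyldimethylsilyloxy)-3-methylpentyl]-9-methoxy-3,3,7-trimethyldeca-1,7,9-trien-1-yl]sulfonyl}benzene | C=C(OC)/C(CC[C@H](C)CCO[Si](C)(C)C(C)(C)C)=C(\C)C[C@H](O[Si](C)(C)C(C)(C)C)CC(C)(C)/C=C/S(=O)(=O)c1ccccc1 | intermediate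
18 | trans-fused cycloadduct: 2,15-bis(tert-butyldimethylsilyloxy)-8-methoxy-6-(phenylsulfonyl)-17-norlabd-8-ene (H-5 trans to C10 methyl; sulfonyl cis to H-5; C2 silyloxy trans to C10 methyl) | CC(C)(C)[Si](C)(C)OCC[C@@H](C)CCC1=C(OC)C[C@@H](S(=O)(=O)c2ccccc2)[C@@H]3C(C)(C)C[C@@H](O[Si](C)(C)C(C)(C)C)C[C@@]13C | intermediate
19 | 2,15-bis(tert-butyldimethylsilyloxy)-6-(phenylsulfonyl)-17-norlabdan-8-one (H-9 cis to H-5; not isolated) | CC(C)(C)[Si](C)(C)OCC[C@@H](C)CC[C@@H]1C(=O)C[C@@H](S(=O)(=O)c2ccccc2)[C@@H]3C(C)(C)C[C@@H](O[Si](C)(C)C(C)(C)C)C[C@@]13C | intermediate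
20 | 2,15-bis(tert-butyldimethylsilyloxy)-17-norlabd-6-en-8-one (trans-fused; H-9 cis to H-5) | CC(C)(C)[Si](C)(C)OCC[C@@H](C)CC[C@@H]1C(=O)C=C[C@@H]2C(C)(C)C[C@@H](O[Si](C)(C)C(C)(C)C)C[C@@]12C | intermediate
21 | lithium 2,15-bis(tert-butyldimethylsilyloxy)-17-norlabd-7-en-8-olate (not isolated) | CC(C)(C)[Si](C)(C)OCC[C@@H](C)CC[C@@H]1C(O[Li])=CC[C@@H]2C(C)(C)C[C@@H](O[Si](C)(C)C(C)(C)C)C[C@@]12C | intermediate
22 | 2,15-bis(tert-butyldimethylsilyloxy)-8-(trifluoromethylsulfonyloxy)-17-norlabd-7-ene | CC(C)(C)[Si](C)(C)OCC[C@@H](C)CC[C@@H]1C(OS(=O)(=O)C(F)(F)F)=CC[C@@H]2C(C)(C)C[C@@H](O[Si](C)(C)C(C)(C)C)C[C@@]12C | intermediate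
23 | tert-butyl{[(2R,4aR,8R,8aR)-8-[(3S)-5-(tert-butyldimethylsilyloxy)-3-methylpentyl]-4,4,7,8a-tetramethyl-1,2,3,4,4a,5,8,8a-octahydronaphthalen-2-yl]oxy}dimethylsilane | CC(C)(C)[Si](C)(C)OCC[C@@H](C)CC[C@@H]1C(C)=CC[C@@H]2C(C)(C)C[C@@H](O[Si](C)(C)C(C)(C)C)C[C@@]12C | intermediate
24 | (2R,4aR,8R,8aR)-8-[(3S)-5-hydroxy-3-methylpentyl]-4,4,7,8a-tetramethyl-1,2,3,4,4a,5,8,8a-octahydronaphthalen-2-ol (not isolated) | OCC[C@@H](C)CC[C@@H]1C(C)=CC[C@@H]2C(C)(C)C[C@@H](O)C[C@@]12C | intermediate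
25 | (2R,4aR,8R,8aR)-8-[(3S)-5-acetoxy-3-methylpentyl]-4,4,7,8a-tetramethyl-1,2,3,4,4a,5,8,8a-octahydronaphthalen-2-yl acetate | CC(=O)OCC[C@@H](C)CC[C@@H]1C(C)=CC[C@@H]2C(C)(C)C[C@@H](OC(C)=O)C[C@@]12C | target

**Count and risks**

Total steps: 17. Longest linear sequence: 13 (steps 1–4 and 9–17, from 1).

Most likely to fail:

1. Step 13. The cycloaddition may be slower than a thermal 1,5-hydrogen shift of the Z-methyl diene, and the exo (cis-fused) mode may compete at the temperature needed. Fallback, from 17 back to 18 and 20: the vinylic C–H next to sulfur is removed with LiN(i-Pr)2 (THF, −78 °C) and the anion acylated with ClCO2Me to give the geminally activated triene F1. This much more electron-poor dienophile should cyclise near room temperature to the cycloadduct F2, ring fusion then being governed by the tether sterics alone. NaSPh in DMF (SN2 demethylation, then decarboxylation of the α-sulfonyl carboxylate) removes the ester and gives 18 together with its C6 epimer F3. Both are taken through step 14, F3 by way of the epimeric ketone F4, and meet at 20 because C6 loses its configuration there.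

2. Step 12. The titanium methylidene may react with the sulfonyl-substituted alkene or methylenate the hindered conjugated ester incompletely, and the methyl enol ether may hydrolyse on isolation. Fallback, from 16 back to 19: i-Bu2AlH reduces the ester to the allylic alcohol F5, MnO2 gives the enal F6, MeMgBr gives the carbinol F7 and Dess–Martin periodinane the methyl enone F8. Kinetic deprotonation of the methyl group (LiN(i-Pr)2, −78 °C) with Et3SiCl gives the 2-(triethylsilyloxy)diene F9, which is cyclised as in step 13 to the silyl enol ether F10. Mild acid converts F10 into 19, which continues with the DBU stage of step 14.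

3. Step 3. Facial discrimination in the catalytic aldol may be incomplete, or may have the opposite sense, for this β-branched aliphatic aldehyde. Fallback, from 4 back to 8: reagent-controlled allylboration with (−)-Ipc2B(allyl) [from (−)-Ipc2BOMe and allylMgBr; si-face addition] gives the homoallylic alcohol F11 and TBSCl the silyl ether F12. Ozonolysis of the terminal alkene (selective as in step 2) gives the β-silyloxy aldehyde F13, and SnCl2-catalysed Roskamp homologation with methyl diazoacetate gives 8.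

**Further compounds**

F1 | step 13 | methyl (2E,6R,8E)-6-(tert-butyldimethylsilyloxy)-9-[(3S)-5-(tert-butyldimethylsilyloxy)-3-methylpentyl]-10-methoxy-4,4,8-trimethyl-2-(phenylsulfonyl)undeca-2,8,10-trienoate | C=C(OC)/C(CC[C@H](C)CCO[Si](C)(C)C(C)(C)C)=C(\C)C[C@H](O[Si](C)(C)C(C)(C)C)CC(C)(C)/C=C(\C(=O)OC)S(=O)(=O)c1ccccc1
F2 | step 13 | cycloadduct 18 carrying an additional methoxycarbonyl group on C6 (ester trans to H-5) | CC(C)(C)[Si](C)(C)OCC[C@@H](C)CCC1=C(OC)C[C@@](C(=O)OC)(S(=O)(=O)c2ccccc2)[C@@H]3C(C)(C)C[C@@H](O[Si](C)(C)C(C)(C)C)C[C@@]13C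
F3 | step 13 | C6 epimer of 18 (sulfonyl trans to H-5) | CC(C)(C)[Si](C)(C)OCC[C@@H](C)CCC1=C(OC)C[C@H](S(=O)(=O)c2ccccc2)[C@@H]3C(C)(C)C[C@@H](O[Si](C)(C)C(C)(C)C)C[C@@]13C
F4 | step 13 | C6 epimer of 19 | CC(C)(C)[Si](C)(C)OCC[C@@H](C)CC[C@@H]1C(=O)C[C@H](S(=O)(=O)c2ccccc2)[C@@H]3C(C)(C)C[C@@H](O[Si](C)(C)C(C)(C)C)C[C@@]13C
F5 | step 12 | (2E,5R,8E)-5-(tert-butyldimethylsilyloxy)-2-[(3S)-5-(tert-butyldimethylsilyloxy)-3-methylpentyl]-3,7,7-trimethyl-9-(phenylsulfonyl)nona-2,8-dien-1-ol | OC/C(CC[C@H](C)CCO[Si](C)(C)C(C)(C)C)=C(\C)C[C@H](O[Si](C)(C)C(C)(C)C)CC(C)(C)/C=C/S(=O)(=O)c1ccccc1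
F6 | step 12 | (2E,5R,8E)-5-(tert-butyldimethylsilyloxy)-2-[(3S)-5-(tert-butyldimethylsilyloxy)-3-methylpentyl]-3,7,7-trimethyl-9-(phenylsulfonyl)nona-2,8-dienal | O=C/C(CC[C@H](C)CCO[Si](C)(C)C(C)(C)C)=C(\C)C[C@H](O[Si](C)(C)C(C)(C)C)CC(C)(C)/C=C/S(=O)(=O)c1ccccc1
F7 | step 12 | (3E,6R,9E)-6-(tert-butyldimethylsilyloxy)-3-[(3S)-5-(tert-butyldimethylsilyloxy)-3-methylpentyl]-4,8,8-trimethyl-10-(phenylsulfonyl)deca-3,9-dien-2-ol (both carbinol epimers) | CC(O)/C(CC[C@H](C)CCO[Si](C)(C)C(C)(C)C)=C(\C)C[C@H](O[Si](C)(C)C(C)(C)C)CC(C)(C)/C=C/S(=O)(=O)c1ccccc1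
F8 | step 12 | (3E,6R,9E)-6-(tert-butyldimethylsilyloxy)-3-[(3S)-5-(tert-butyldimethylsilyloxy)-3-methylpentyl]-4,8,8-trimethyl-10-(phenylsulfonyl)deca-3,9-dien-2-one | CC(=O)/C(CC[C@H](C)CCO[Si](C)(C)C(C)(C)C)=C(\C)C[C@H](O[Si](C)(C)C(C)(C)C)CC(C)(C)/C=C/S(=O)(=O)c1ccccc1
F9 | step 12 | {[(1E,5R,7E)-5-(tert-butyldimethylsilyloxy)-8-[(3S)-5-(tert-butyldimethylsilyloxy)-3-methylpentyl]-3,3,7-trimethyl-9-(triethylsilyloxy)deca-1,7,9-trien-1-yl]sulfonyl}benzene | C=C(O[Si](CC)(CC)CC)/C(CC[C@H](C)CCO[Si](C)(C)C(C)(C)C)=C(\C)C[C@H](O[Si](C)(C)C(C)(C)C)CC(C)(C)/C=C/S(=O)(=O)c1ccccc1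
F10 | step 12 | cycloadduct 18 with triethylsilyloxy in place of methoxy on C8 | CC(C)(C)[Si](C)(C)OCC[C@@H](C)CCC1=C(O[Si](CC)(CC)CC)C[C@@H](S(=O)(=O)c2ccccc2)[C@@H]3C(C)(C)C[C@@H](O[Si](C)(C)C(C)(C)C)C[C@@]13C
F11 | step 3 | (4S,7E)-6,6-dimethyl-8-(phenylsulfonyl)octa-1,7-dien-4-ol | C=CC[C@H](O)CC(C)(C)/C=C/S(=O)(=O)c1ccccc1
F12 | step 3 | tert-butyl{[(4S,7E)-6,6-dimethyl-8-(phenylsulfonyl)octa-1,7-dien-4-yl]oxy}dimethylsilane | C=CC[C@H](O[Si](C)(C)C(C)(C)C)CC(C)(C)/C=C/S(=O)(=O)c1ccccc1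
F13 | step 3 | (3R,6E)-3-(tert-butyldimethylsilyloxy)-5,5-dimethyl-7-(phenylsulfonyl)hept-6-enal | O=CC[C@H](O[Si](C)(C)C(C)(C)C)CC(C)(C)/C=C/S(=O)(=O)c1ccccc1
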